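The south-east run, charged with twice as much nucleophile as electrophile, has 25.0% of its electrophile left at 5.00 h. A second-order law, with the nucleophile counted net of impurity, turns that reading into an average rate constant of 0.510 M⁻¹ h⁻¹.

common to all: electrophile 0.40 M
- south-east: nucleophile 0.80 M; free base 0.60 M; protic impurity 0.060 M; run made earlier
- south-west: nucleophile 0.40 M; free base 0.60 M; protic impurity 0.040 M; run made earlier
- green: nucleophile 0.800 M; free base 0.600 M; protic impurity 0.0400 M; time 25 h
- violet: nucleophile 0.800 M; free base 1.20 M; protic impurity 0.0400 M; time 25 h
- blue: nucleophile 0.800 M; free base 2.40 M; protic impurity 0.0400 M; time 25 h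

| run | time / h | electrophile / % | product / % |
|---|---|---|---|
| south-east | 0.417 | 81.1 | 19.1 |
| south-east | 0.667 | 72.6 | 27.3 |
| south-east | 1.00 | 64.0 | 36.5 |
| south-east | 1.33 | 57.2 | 43.2 |
| south-east | 2.00 | 47.3 | 52.9 |
| south-east | 3.00 | 37.4 | 61.8 |
| south-east | 5.00 | 25.0 | 74.5 |
| south-west | 0.667 | 85.4 | 14.8 |
| south-west | 1.33 | 75.4 | 24.1 |
| south-west | 2.00 | 69.1 | 31.0 |
| south-west | 3.00 | 61.9 | 37.5 |
| south-west | 4.00 | 57.4 | 42.6 |
| south-west | 5.00 | 53.3 | 46.6 |

(readings scatter by 0.3 percentage points)

- the earlier runs were read with a standard deviation of 0.3 percentage points
- no earlier run changes the charge of free base; that part of a forecast is a guess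

1. part of the electrophile that has reacted at the end, green
2. part of the electrophile that has reacted at the end, violet
3. part of the electrophile that has reacted at the end, blue
4. what raising the concentration of free base from its lowest to its highest value here does to the part of the electrophile that has reacted (changes below 5 percentage points count as none) (it rises / no change / it falls)

I fold each flask into one number, which I call the reach: that rate constant, times the spare nucleophile, times the time. The spare is the nucleophile charged less one equivalent each for electrophile and impurity, in green 0.360 M, so the reach of green is 4.59. A large positive reach means the electrophile is consumed with nucleophile to spare. The electrophile left, as a part of its charge, is the spare divided by the net nucleophile times the exponential of the reach, less the electrophile charged, and for green I reckon 99.5% reacted.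

Is one number enough? With the same constant the south-west run should keep 53.4% at 5.00 h, and it reads 53.3%. For the first south-east reading, though, I reckon 86.0% left, more than the 81.1% read, so the constant is an average and the south-east run starts faster than it says. Free base has no place in the reach and no earlier run changed its charge, so I guess that violet and blue match green, with no change.

The forecast differs: 90%, 83% and 72%, so it falls, reasoning that “something active is dying with time”.

Green, violet and blue give 99.4%, 99.7% and 99.9%, and since the difference of 0.5 percentage points is below the margin of 5 points, the trend counts as no change.

    nucleophile + protic impurity → quenched reagent (k = 2.50 M⁻¹ h⁻¹)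
    electrophile + nucleophile → acid set free + product (k = 0.740 M⁻¹ h⁻¹)
    acid set free + free base ⇌ salt of the base (K = 22000 M⁻¹, k = 2.00 M⁻¹ h⁻¹)
    nucleophile + acid set free ⇌ protonated nucleophile, settled at all times (K = 40.0 M⁻¹)

A neighbour flask, like green but with 0.32 M of nucleophile, has a spare of −0.120 M. The negative sign marks nucleophile as the limiting reagent, and the reach is −1.53. The same reckoning gives 64.6% reacted, and that flask gives 65.4%, with 5.3% of its nucleophile still free and 34.6% of its electrophile left.

Readings and results were generated by integration from invented constants.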